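The number I started from was 0.574: intermediate over substrate at the first beta reading, as fractions of the charge, with substrate taken as what the intermediate and product readings leave.

| flask | substrate | temperature | remark | time |
|---|---|---|---|---|
| zeta | 1 M | −12 °C | run made earlier |  |
| beta | 1.5 M | 37 °C | run made earlier |  |
| birch | 2.0 M | −5 °C |  | 3.0 min |
| alder | 2.0 M | 25 °C |  | 3.0 min |
| larch | 2.0 M | 55 °C |  | 3.0 min |
| oak | 2.0 M | −35 °C |  | 3.0 min |

zeta run (percent of the substrate charged)

| time / min | intermediate / % | product / % |
|---|---|---|
| 0.833 | 14.4 | 0.8 |
| 2.00 | 31.2 | 0.2 |
| 2.50 | 36.3 | 0 |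
| 4.00 | 50.5 | 1.6 |

beta run (percent of the substrate charged)

| time / s | intermediate / % | product / % |
|---|---|---|
| 10.0 | 30.9 | 15.3 |
| 12.0 | 27.9 | 18.3 |
| 30.0 | 18.4 | 36.8 |

(standard deviation of a reading: 1 percentage point)

- the analysis behind the earlier runs scatters by 1 percentage point, standard deviation

- the best flask by amount of intermediate, in percent of the substrate charged; "all alike" if 1.5 percentage points covers them all (birch / alder / larch / oak / all alike)
- amount of intermediate at the end, in percent of the substrate charged, birch
- amount of intermediate at the end, in percent of the substrate charged, alder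
- amount of intermediate at the end, in percent of the substrate charged, larch
- amount of intermediate at the end, in percent of the substrate charged, oak

For larch I wanted the standing ratio, intermediate over substrate once the step between them has relaxed (a pre-equilibrium). I assumed that step first order both ways, so the charge and the time drop out of the ratio. That leaves a warm ratio and a cold one, joined by a straight line of ln ratio against temperature. Larch lies beyond beta by 0.367 of the span from zeta to beta. One point of scatter on the beta intermediate reading, which also shifts the substrate taken as the remainder, therefore moves the larch ratio by about 6.97%, while a cold ratio wrong by a factor 2 moves it by a factor 1.29, so a crude cold ratio would do. In zeta the apparent first-order constant sagged from 0.187 min⁻¹ to 0.176 min⁻¹. A reversible rise sags in proportion to time over the ratio, which gave a cold ratio near 3.13. So the standing ratio in larch came to 0.308. Taking beta's drain of 0.878 min⁻¹ over to larch unchanged, as a rough assumption, larch would keep 7.17% of the charge as substrate plus intermediate, so my figure for larch was 1.69%.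

The forecast gave birch as best, with 58% for birch, 15% for alder, 0.1% for larch and 2.5% for oak; of larch it said “everything has drained”. My larch figure stood higher than that.

The flasks gave birch as best at 65.3%; the forecast's figure for birch is what one gets with rates doubled for every 10 degrees from the zeta run. Alder gave 15.3%, larch 1.73% and oak 2.45%.

    substrate ⇌ intermediate (K = 1.30, k = 0.170 s⁻¹, Ea = 70.0 kJ mol⁻¹, ΔH = −45.0 kJ mol⁻¹)
    intermediate ⇌ product (K = 8.10, k = 0.0130 s⁻¹, Ea = 86.0 kJ mol⁻¹, ΔH = −36.0 kJ mol⁻¹)
    intermediate → decomposed reagent (k = 0.00120 s⁻¹, Ea = 86.0 kJ mol⁻¹)
    2 substrate → homo dimer (k = 0.00190 L mol⁻¹ s⁻¹, Ea = 61.0 kJ mol⁻¹)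
    (constants at 25 °C)

Larch ended with 7.0% substrate, and the standing ratio turns that into 2.16% of intermediate, against 1.73%. The back reaction is part of the reason larch ends so low: with it struck out, larch ends at 6.00% instead of 1.73%. Oak stayed low partly because of the length of its run: at 30.0 min it stood at 21.7% against 2.45%. In the neighbour charged with 1.2 M, substrate ended at 9.9%, so the ratio gave 3.05%; that flask gave 2.45%.

The data stem from a simulated flask for an exercise; scatter was added.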